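**Retrosynthetic overview**

- The target is guibourtinidol-(4α→6)-fisetinidol; the last two steps only remove one acetate and five benzyl ethers.
- Key disconnection: ring C of the upper unit is opened at C2–C3 and, in the same operation, the interflavan bond C4–C6 (lower unit) is cut. This leads to an acyclic aryl 4-(benzyloxy)benzyl ether carrying an (E)-2-acetoxyvinyl group, plus tri-O-benzyl-(−)-fisetinidol.
- Enabling feature: the 4'-oxygen of ring B is para to C2, so O1–C2H2 is a para-alkoxybenzyl ether from which an oxidant can take hydride. The 7-oxygen of ring A is para (and O1 ortho) to C4a, so C3 is the nucleophilic β-carbon of a para-alkoxystyrene and C4 becomes the quinone-methide-like flavan-4-yl cation of the presumed biosynthesis.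
- Order of ring formation: rings A and B of the upper unit and all three rings of the lower unit are bought; ring C of the upper unit is the only ring made, in the key step, together with the stereocentres C2, C3 and C4.
- The cyclisation precursor comes from 4-(benzyloxy)-2-hydroxybenzaldehyde in four steps (O-alkylation with the ring B unit, boron-Wittig olefination, trifluoroborate formation, copper-catalysed acetoxylation).

Key step: step 6

Assumption: (−)-fisetinidol and, for one fallback, (+)-garbanzol are taken as purchasable natural flavonoids; the sense of induction of the chiral phosphate in step 6 cannot be predicted with certainty, so the enantiomer of the acid that gives the (2R) upper unit is chosen by trial.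

**Step 1**
Reactants: 1 4-(benzyloxy)-2-hydroxybenzaldehyde; 2 4-(benzyloxy)benzyl chloride
Product: 3 4-(benzyloxy)-2-{[4-(benzyloxy)benzyl]oxy}benzaldehyde
Conditions: K2CO3, DMF, 60 °C
Reagents that add atoms: none
Why: Williamson ether synthesis, in which the phenoxide displaces the reactive benzylic chloride (SN2) and installs C2 and ring B on O1; no stereocentre is formed.

**Step 2**
Reactants: 3 4-(benzyloxy)-2-{[4-(benzyloxy)benzyl]oxy}benzaldehyde; 4 bis(pinacolatoboryl)methane
Product: 5 (E)-2-(2-{4-(benzyloxy)-2-[(4-(benzyloxy)benzyl)oxy]phenyl}ethenyl)-4,4,5,5-tetramethyl-1,3,2-dioxaborolane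
Conditions: lithium 2,2,6,6-tetramethylpiperidide (LiTMP), THF, 0 °C, then 3, −78 °C → rt
Reagents that add atoms: none
Why: Boron-Wittig olefination, in which the α-boryl carbanion adds to the non-enolisable aldehyde and syn B–O elimination should give the (E)-alkenyl boronate, bringing in the carbon that becomes C3.

**Step 3**
Reactants: 5 (E)-alkenyl pinacol boronate
Product: 6 potassium (E)-(2-{4-(benzyloxy)-2-[(4-(benzyloxy)benzyl)oxy]phenyl}ethenyl)trifluoroborate
Conditions: KHF2 (aq.), MeOH, rt
Reagents that add atoms: potassium hydrogen difluoride, [K+].F[H-]F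
Why: Standard exchange of a pinacol boronate into the trifluoroborate salt, the boron form that couples best in the next step; the alkene geometry is untouched.

**Step 4**
Reactants: 6 potassium (E)-alkenyltrifluoroborate
Product: 7 (E)-2-{4-(benzyloxy)-2-[(4-(benzyloxy)benzyl)oxy]phenyl}ethenyl acetate
Conditions: AcOH, CuBr (cat.), DMAP, 4 Å MS, O2 (1 atm), MeCN, 40 °C
Reagents that add atoms: acetic acid, CC(=O)O
Why: Copper-catalysed oxidative C–O coupling of a carboxylic acid with an alkenyltrifluoroborate (Chan–Lam type), which should place the future C3 oxygen on the boron-bearing carbon with retention of the (E)-geometry.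

**Step 5**
Reactants: 8 (−)-fisetinidol
Product: 9 7,3',4'-tri-O-benzyl-(−)-fisetinidol
Conditions: BnBr (3.3 equiv), K2CO3, DMF, rt, argon
Reagents that add atoms: benzyl bromide, BrCc1ccccc1
Why: Williamson benzylation under carbonate conditions, which should alkylate the three phenoxides and leave the secondary 3-OH and both stereocentres untouched.

**Step 6**
Reactants: 7 (E)-enol acetate; 9 7,3',4'-tri-O-benzyl-(−)-fisetinidol
Product: 12 3-O-acetyl-7,4'-di-O-benzylguibourtinidol-(4α→6)-7,3',4'-tri-O-benzylfisetinidol, via oxocarbenium ion 10 (not isolated), via acetoxonium ion 11 (not isolated)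
Conditions: DDQ (1.1 equiv), 3,3'-bis(2,4,6-triisopropylphenyl)-1,1'-binaphthyl-2,2'-diyl hydrogen phosphate [TRIP, 1.0 equiv, recovered; a single enantiomer, of the handedness that gives (2R)-11], 4 Å MS, CH2Cl2 (0.02 M), −20 °C; then 9 (3 equiv), TMSOTf (0.1 equiv), −78 → −20 °C
Reagents that add atoms: none
Why: Proposed new method: DDQ should abstract hydride from the O1–CH2 group of 7 (a para-alkoxybenzyl ether because ring B carries its 4'-oxygen) to give oxocarbenium ion 10 paired with the chiral phosphate; C3 of the (E)-enol acetate then attacks C2 in a Prins cyclisation, the charge arrives at C4 where the para 7-benzyloxy group and O1 stabilise it as the quinone-methide-like flavan-4-yl cation and the neighbouring acetate caps it as the cis-fused acetoxonium ion 11, and added 9 opens 11 at C4 through its C6 in a Friedel–Crafts alkylation that copies the flavan-4-yl cation capture assumed in proanthocyanidin biosynthesis. The closest known reaction types are the DDQ-mediated oxidative cyclisation of para-methoxybenzyl alkyl ethers onto tethered enol acetates, chiral phosphate ion-pair control of additions to cyclic aryl oxocarbenium ions, and the Lewis-acid coupling of C4-activated 3-O-acyl flavans with benzylated flavan-3-ols; new are the aryl ether substrate, attack through the acetoxy-bearing alkene carbon and the merger into one pot. Ring C is closed in the 6-endo-trig mode (cation–olefin closure onto the distal alkene carbon), and the transient acetoxonium ring is closed by neighbouring-group attack of the acetate carbonyl oxygen on C4 and reopened in the same pot. C2 (R) is to be set by the phosphate counter-anion shielding one face of the (E)-oxocarbenium ion, C3 (S) follows from the (E)-alkene geometry in a half-chair transition state with the aryl and acetoxy groups pseudo-equatorial (2,3-trans), and C4 (α-aryl) follows from anti opening of the acetoxonium bridge (3,4-trans). The step needs 6-endo over 5-exo closure, secured because C3 is the β-carbon of a para-alkoxystyrene that stays conjugated with ring A while the acetoxy oxygen is a poor donor, and C6 over C8 attack in 9, secured because C6 is para to the ring oxygen and has only one ortho substituent. Imperfect facial control would show up as a diastereomer of 12 that chromatography can remove, not as an enantiomer, because 9 is enantiopure.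

**Step 7**
Reactants: 12 3-O-acetyl penta-O-benzyl dimer
Product: 13 7,4'-di-O-benzylguibourtinidol-(4α→6)-7,3',4'-tri-O-benzylfisetinidol
Conditions: K2CO3 (0.2 equiv), MeOH/THF, rt
Reagents that add atoms: none
Why: Base-catalysed transesterification (methanolysis) cleaves the acyl–oxygen bond, so the C3 oxygen and its configuration are retained, and the fully benzylated flavan units have no free phenol through which C2 could epimerise.

**Step 8**
Reactants: 13 penta-O-benzyl dimer
Product: 14 guibourtinidol-(4α→6)-fisetinidol (target)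
Conditions: H2 (1 atm), Pd(OH)2/C, THF/MeOH, rt
Reagents that add atoms: none
Why: Catalytic hydrogenolysis should cleave the five aryl benzyl ethers, while the cyclic C2–O1 bonds and the C4 diarylmethine are expected to survive these mild neutral conditions, as is usual for benzylated proanthocyanidins.

**Compound list**

1 | 4-(benzyloxy)-2-hydroxybenzaldehyde | O=Cc1ccc(OCc2ccccc2)cc1O | starting material
2 | 4-(benzyloxy)benzyl chloride | ClCc1ccc(OCc2ccccc2)cc1 | starting material
3 | 4-(benzyloxy)-2-{[4-(benzyloxy)benzyl]oxy}benzaldehyde | O=Cc1ccc(OCc2ccccc2)cc1OCc1ccc(OCc2ccccc2)cc1 | intermediate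
4 | bis(pinacolatoboryl)methane, 2,2'-methylenebis(4,4,5,5-tetramethyl-1,3,2-dioxaborolane) | CC1(C)OB(CB2OC(C)(C)C(C)(C)O2)OC1(C)C | starting material
5 | (E)-2-(2-{4-(benzyloxy)-2-[(4-(benzyloxy)benzyl)oxy]phenyl}ethenyl)-4,4,5,5-tetramethyl-1,3,2-dioxaborolane | CC1(C)OB(/C=C/c2ccc(OCc3ccccc3)cc2OCc2ccc(OCc3ccccc3)cc2)OC1(C)C | intermediate
6 | potassium (E)-(2-{4-(benzyloxy)-2-[(4-(benzyloxy)benzyl)oxy]phenyl}ethenyl)trifluoroborate | [K+].F[B-](F)(F)/C=C/c1ccc(OCc2ccccc2)cc1OCc1ccc(OCc2ccccc2)cc1 | intermediate
7 | (E)-2-{4-(benzyloxy)-2-[(4-(benzyloxy)benzyl)oxy]phenyl}ethenyl acetate | CC(=O)O/C=C/c1ccc(OCc2ccccc2)cc1OCc1ccc(OCc2ccccc2)cc1 | intermediate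
8 | (−)-fisetinidol, (2R,3S)-2-(3,4-dihydroxyphenyl)chromane-3,7-diol | Oc1ccc2c(c1)O[C@H](c1ccc(O)c(O)c1)[C@@H](O)C2 | starting material
9 | 7,3',4'-tri-O-benzyl-(−)-fisetinidol, (2R,3S)-7-(benzyloxy)-2-[3,4-bis(benzyloxy)phenyl]chroman-3-ol | c1ccccc1COc1ccc2c(c1)O[C@H](c1ccc(OCc3ccccc3)c(OCc3ccccc3)c1)[C@@H](O)C2 | intermediate
10 | aryl oxocarbenium ion: [2-((E)-2-acetoxyethenyl)-5-(benzyloxy)phenyl][4-(benzyloxy)benzylidene]oxonium | CC(=O)O/C=C/c1ccc(OCc2ccccc2)cc1[O+]=Cc1ccc(OCc2ccccc2)cc1 | intermediate
11 | acetoxonium ion: 7-(benzyloxy)-2-[4-(benzyloxy)phenyl]flavan with the C3 and C4 oxygens bridged as a 2-methyl-1,3-dioxolan-2-ylium ring (2R; aryl at C2 α, both oxygens β; 2,3-trans-3,4-cis) | c1ccccc1COc1ccc([C@H]2Oc3cc(OCc4ccccc4)ccc3[C@@H]3[O+]=C(C)O[C@H]23)cc1 | intermediate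
12 | 3-O-acetyl-7,4'-di-O-benzylguibourtinidol-(4α→6)-7,3',4'-tri-O-benzylfisetinidol (upper unit 2R,3S with 4α-aryl, all-trans; lower unit 2R,3S) | c1ccccc1COc1ccc([C@H]2Oc3cc(OCc5ccccc5)ccc3[C@@H](c3cc4c(cc3OCc5ccccc5)O[C@H](c3ccc(OCc5ccccc5)c(OCc5ccccc5)c3)[C@@H](O)C4)[C@@H]2OC(C)=O)cc1 | intermediate
13 | 7,4'-di-O-benzylguibourtinidol-(4α→6)-7,3',4'-tri-O-benzylfisetinidol (upper unit 2R,3S with 4α-aryl, all-trans; lower unit 2R,3S) | c1ccccc1COc1ccc([C@H]2Oc3cc(OCc5ccccc5)ccc3[C@@H](c3cc4c(cc3OCc5ccccc5)O[C@H](c3ccc(OCc5ccccc5)c(OCc5ccccc5)c3)[C@@H](O)C4)[C@@H]2O)cc1 | intermediate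
14 | guibourtinidol-(4α→6)-fisetinidol (upper unit 2R,3S,4R; lower unit 2R,3S) | Oc1ccc([C@H]2Oc3cc(O)ccc3[C@@H](c3cc4c(cc3O)O[C@H](c3ccc(O)c(O)c3)[C@@H](O)C4)[C@@H]2O)cc1 | target

**Totals**

Total step count: 8. Longest linear sequence: 7 steps (steps 1, 2, 3, 4, 6, 7, 8); step 5 is a one-step side branch.

**Steps most likely to fail**

Step 6 (Proposed new method). Several processes may defeat it:
- hydride abstraction may be slow on an aryl para-alkoxybenzyl ether, or the oxidant may attack the electron-rich styrene instead;
- closure may leak to the 5-exo mode through C4;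
- the phosphate may give poor facial selectivity;
- the C4 cation may lose the C3 proton before the nucleophile is added.

The fallback uses only known chemistry. It sets out from compound 9 together with purchased (+)-garbanzol [(2R,3R)-3,7,4'-trihydroxyflavanone, Oc1ccc([C@H]2Oc3cc(O)ccc3C(=O)[C@@H]2O)cc1] and comes back to the route at compound 13. Benzylation of the two phenols (BnBr, K2CO3, DMF, rt) should give 7,4'-di-O-benzylgarbanzol F1. Reduction with NaBH4 (MeOH/THF, 0 °C) should give the 2,3-trans-3,4-trans diol 7,4'-di-O-benzylleucoguibourtinidin F2. Acid-mediated condensation of F2 with excess 9 (TMSOTf or BF3·OEt2, CH2Cl2, −78 → −20 °C) is the established flavan-3,4-diol/flavan-3-ol coupling; it should form the 4α→6 bond trans to the 3-hydroxyl and deliver 13, which is carried on through step 8.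

Step 4. Protodeboronation or oxidative homocoupling of the electron-rich styryl trifluoroborate may outrun C–O bond formation, and any E to Z isomerisation would erode the 2,3-trans selectivity of step 6. The fallback sets out from compound 3 and comes back at compound 7. Claisen–Schmidt condensation of 3 with acetone (NaOH, acetone/EtOH, rt) should give (E)-4-{4-(benzyloxy)-2-[(4-(benzyloxy)benzyl)oxy]phenyl}but-3-en-2-one F3. Baeyer–Villiger oxidation (mCPBA, NaHCO3, CH2Cl2, 0 °C), in which the alkenyl group migrates in preference to methyl with retention of the double-bond geometry, should then give enol acetate 7.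

Step 2. Incomplete conversion or loss of (E)-selectivity in the boron-Wittig elimination may occur on the hindered, electron-rich ortho-alkoxy aldehyde. The fallback sets out from compound 3 and comes back at compound 5. Ohira–Bestmann homologation (dimethyl (1-diazo-2-oxopropyl)phosphonate, K2CO3, MeOH, rt) should give 4-(benzyloxy)-2-{[4-(benzyloxy)benzyl]oxy}-1-ethynylbenzene F4. Zirconium-catalysed syn-hydroboration with pinacolborane (Cp2ZrHCl cat., Et3N, neat or CH2Cl2, 60 °C) should give the (E)-alkenyl boronate 5.

**Further compounds**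

F1 | step 6 | 7,4'-di-O-benzylgarbanzol, (2R,3R)-7-(benzyloxy)-2-[4-(benzyloxy)phenyl]-3-hydroxychroman-4-one | c1ccccc1COc1ccc([C@H]2Oc3cc(OCc4ccccc4)ccc3C(=O)[C@@H]2O)cc1
F2 | step 6 | 7,4'-di-O-benzylleucoguibourtinidin, (2R,3S,4R)-7-(benzyloxy)-2-[4-(benzyloxy)phenyl]chromane-3,4-diol | c1ccccc1COc1ccc([C@H]2Oc3cc(OCc4ccccc4)ccc3[C@@H](O)[C@@H]2O)cc1
F3 | step 4 | (E)-4-{4-(benzyloxy)-2-[(4-(benzyloxy)benzyl)oxy]phenyl}but-3-en-2-one | CC(=O)/C=C/c1ccc(OCc2ccccc2)cc1OCc1ccc(OCc2ccccc2)cc1
F4 | step 2 | 4-(benzyloxy)-2-{[4-(benzyloxy)benzyl]oxy}-1-ethynylbenzene | C#Cc1ccc(OCc2ccccc2)cc1OCc1ccc(OCc2ccccc2)cc1
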